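**Retrosynthetic overview**

- Feature: in ring C, the carbonyl carbon C4 and the hydroxyl-bearing carbon C3 are neighbours. With C2–C3 saturated they form an acyloin, so C3–C4 is cut to two formyl groups joined through O1 and C2, and is made by carbene-induced polarity reversal of the ring A formyl carbon.
- Ring order: rings A and B come from bought arenes; ring C is closed last (step 9), then dehydrogenated to the pyranone and debenzylated.
- Dialdehyde 13 comes from the O1–C2 ether of salicylaldehyde 7 and α-bromo arylacetate 10, followed by reduction and re-oxidation of both carbonyl carbons.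
- Ring A piece 7 comes from the symmetric 3,5-bis(benzyloxy)phenol: the chain goes on the carbon between the two benzyloxy groups (lithiation, oxetane opening), the formyl group ortho to the phenol. The symmetry fixes the chain at C6 of the flavonol.

Key step: step 9

Remark on the chemistry: compounds 10–15 (and F1, F3, F4) carry stereocentres that are not controlled and are drawn without descriptors (racemates or diastereomer mixtures). All of them are erased in step 10 and the target is achiral. Methyl 2-[4-(benzyloxy)phenyl]acetate (8) is taken as purchasable.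

**Route**

Step 1
Reactants: 1 3,5-bis(benzyloxy)phenol
Product: 2 [3,5-bis(benzyloxy)phenoxy]tri(propan-2-yl)silane
Conditions: TIPSCl, imidazole, DMF, rt
Reagents that add atoms: chlorotri(propan-2-yl)silane, CC(C)[Si](Cl)(C(C)C)C(C)C
Why: Silylation of the phenol with a silyl chloride and imidazole installs a bulky, weakly coordinating group that masks the phenol and keeps the lithiation of step 2 away from its ortho positions.

Step 2
Reactants: 2 [3,5-bis(benzyloxy)phenoxy]tri(propan-2-yl)silane; 3 2,2-dimethyloxetane
Product: 5 4-[2,6-bis(benzyloxy)-4-{[tri(propan-2-yl)silyl]oxy}phenyl]-2-methylbutan-2-ol, via aryllithium 4 (not isolated)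
Conditions: n-BuLi, THF, −20 to 0 °C; then 3, BF3·OEt2, −78 °C; H2O
Reagents that add atoms: none
Why: Directed ortho-metalation at the carbon flanked by both benzyloxy groups (cooperative coordination, kept cold to avoid benzylic deprotonation) followed by BF3-assisted SN2 opening of the oxetane at its unsubstituted CH2–O carbon should install the 3-hydroxy-3-methylbutyl chain in one operation.

Step 3
Reactants: 5 4-[2,6-bis(benzyloxy)-4-{[tri(propan-2-yl)silyl]oxy}phenyl]-2-methylbutan-2-ol
Product: 6 3,5-bis(benzyloxy)-4-(3-hydroxy-3-methylbutyl)phenol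
Conditions: Bu4NF, THF, 0 °C to rt; H2O
Reagents that add atoms: none
Why: Fluoride-induced cleavage of the aryl silyl ether frees the phenol without touching the benzyl ethers or the tertiary alcohol.

Step 4
Reactants: 6 3,5-bis(benzyloxy)-4-(3-hydroxy-3-methylbutyl)phenol
Product: 7 2,4-bis(benzyloxy)-6-hydroxy-3-(3-hydroxy-3-methylbutyl)benzaldehyde
Conditions: MgCl2, Et3N, (CH2O)n, MeCN, reflux; dilute aq. HCl work-up (cold, brief)
Reagents that add atoms: paraformaldehyde (as formaldehyde), C=O
Why: The magnesium phenoxide-directed ortho-formylation (Casnati–Skattebøl reaction) acts only ortho to the free phenol, and since the two ortho positions of 6 are equivalent by symmetry a single aldehyde should form, with the chain between the two benzyloxy groups as needed for C6.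

Step 5
Reactants: 8 methyl 2-[4-(benzyloxy)phenyl]acetate
Product: 10 methyl 2-[4-(benzyloxy)phenyl]-2-bromoacetate (racemic), via lithium enolate 9 (not isolated)
Conditions: LiN(SiMe3)2, THF, −78 °C; then cannulated into NBS, THF, −78 °C; H2O
Reagents that add atoms: N-bromosuccinimide, O=C1CCC(=O)N1Br
Why: Electrophilic bromination of the ester enolate (inverse addition to suppress self-alkylation) gives the α-bromo ester and, unlike radical bromination, spares the CH2 of the benzyl ether.

Step 6
Reactants: 7 2,4-bis(benzyloxy)-6-hydroxy-3-(3-hydroxy-3-methylbutyl)benzaldehyde; 10 methyl 2-[4-(benzyloxy)phenyl]-2-bromoacetate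
Product: 11 methyl 2-[3,5-bis(benzyloxy)-2-formyl-4-(3-hydroxy-3-methylbutyl)phenoxy]-2-[4-(benzyloxy)phenyl]acetate (racemic)
Conditions: K2CO3, DMF, rt
Reagents that add atoms: none
Why: Williamson etherification, an SN2 displacement of the activated benzylic α-bromo ester by the phenoxide, forms the O1–C2 bond, and carbonate at room temperature should be too mild to drive the aldol closure of the ester α-carbon onto the neighbouring formyl group.

Step 7
Reactants: 11 methyl 2-[3,5-bis(benzyloxy)-2-formyl-4-(3-hydroxy-3-methylbutyl)phenoxy]-2-[4-(benzyloxy)phenyl]acetate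
Product: 12 2-[3,5-bis(benzyloxy)-2-(hydroxymethyl)-4-(3-hydroxy-3-methylbutyl)phenoxy]-2-[4-(benzyloxy)phenyl]ethan-1-ol (racemic)
Conditions: LiAlH4, THF, 0 °C; then H2O, 15% aq. NaOH, H2O
Reagents that add atoms: none
Why: Hydride reduction takes the ester and the aryl aldehyde to primary alcohols, so that the future C3 and C4 reach the same oxidation level and can be raised together.

Step 8
Reactants: 12 2-[3,5-bis(benzyloxy)-2-(hydroxymethyl)-4-(3-hydroxy-3-methylbutyl)phenoxy]-2-[4-(benzyloxy)phenyl]ethan-1-ol
Product: 13 2,4-bis(benzyloxy)-6-{1-[4-(benzyloxy)phenyl]-2-oxoethoxy}-3-(3-hydroxy-3-methylbutyl)benzaldehyde (racemic)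
Conditions: Dess–Martin periodinane, NaHCO3, CH2Cl2, 0 °C to rt; used at once
Reagents that add atoms: none
Why: Dess–Martin oxidation of the benzylic and the primary alcohol under bicarbonate buffer should give both formyl groups under near-neutral conditions that do not enolise the labile α-aryl-α-aryloxy aldehyde, while the tertiary alcohol cannot be oxidised.

Step 9
Reactants: 13 2,4-bis(benzyloxy)-6-{1-[4-(benzyloxy)phenyl]-2-oxoethoxy}-3-(3-hydroxy-3-methylbutyl)benzaldehyde
Product: 14 5,7-bis(benzyloxy)-2-[4-(benzyloxy)phenyl]-3-hydroxy-6-(3-hydroxy-3-methylbutyl)-2,3-dihydro-4H-chromen-4-one (racemic, mixture of diastereomers)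
Conditions: 2-phenyl-6,7-dihydro-5H-pyrrolo[2,1-c][1,2,4]triazol-2-ium tetrafluoroborate (20 mol %), DBU (18 mol %), toluene, rt, Ar
Reagents that add atoms: none
Why: Proposed new method: the triazolylidene adds to the ring A formyl group, proton transfer gives the Breslow intermediate (an acyl anion equivalent at the future C4), this attacks the tethered aliphatic formyl carbon (future C3), and loss of the carbene leaves the C4 ketone beside the C3 carbinol in an isomerisation with no by-product. The closest known reactions are the carbene-catalysed intramolecular crossed benzoin cyclisation of 2-(2-oxoalkoxy)benzaldehydes (aldehyde–ketone) to 3-hydroxychroman-4-ones and intermolecular cross-benzoin reactions with an aromatic donor and an α-branched, α-heteroatom-substituted aliphatic acceptor, but an acceptor aldehyde with an α-aryloxy group inside this tether has not been shown. Ring C closes in a 6-exo-trig mode through the O1 tether, which also lets the cross reaction outrun dimerisation. The C3 carbinol centre forms without external control (the 2,3-trans isomer is expected to prevail after base equilibration) and is erased together with C2 in step 10. The step needs the aromatic formyl group, not the α-aryloxy aldehyde, to be the donor, because a Breslow intermediate at C3 could expel the ring A aryloxide; this should be secured by the benzylic acidity of the aryl–carbene adduct, the α,α-disubstitution of the aliphatic aldehyde, an N-phenyl carbene without ortho substituents (small enough for the 2,6-dioxygenated aldehyde), and DBU kept below the triazolium loading so that no free amidine enolises the aliphatic aldehyde. If the aliphatic formyl group nevertheless acts as donor and closes, the regioisomeric 4-hydroxy-3-ketone should drift through the shared enediol toward the conjugated aryl ketone 14 and is in any case oxidised to the same dione in step 10.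

Step 10
Reactants: 14 5,7-bis(benzyloxy)-2-[4-(benzyloxy)phenyl]-3-hydroxy-6-(3-hydroxy-3-methylbutyl)-2,3-dihydro-4H-chromen-4-one
Product: 16 5,7-bis(benzyloxy)-2-[4-(benzyloxy)phenyl]-3-hydroxy-6-(3-hydroxy-3-methylbutyl)-4H-chromen-4-one, via chromane-3,4-dione 15 (not isolated)
Conditions: I2, KOAc, AcOH, 90 °C
Reagents that add atoms: none
Why: Iodine–acetate dehydrogenation of a dihydroflavonol proceeds by enolisation to the 3,4-enediol, oxidation by iodine to the 3,4-dione and tautomerisation through C2–H to the aromatic pyranone, with the buffered medium sparing the tertiary alcohol and the benzyl ethers.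

Step 11
Reactants: 16 5,7-bis(benzyloxy)-2-[4-(benzyloxy)phenyl]-3-hydroxy-6-(3-hydroxy-3-methylbutyl)-4H-chromen-4-one
Product: 17 3,5,7-trihydroxy-6-(3-hydroxy-3-methylbutyl)-2-(4-hydroxyphenyl)-4H-chromen-4-one (target)
Conditions: H2 (1 atm), 10% Pd/C, EtOAc–MeOH, rt
Reagents that add atoms: none
Why: Hydrogenolysis of the three aryl benzyl ethers over palladium should leave the flavonol C2=C3 bond and the non-benzylic tertiary alcohol untouched, and the neutral medium avoids cyclisation of the chain onto the freed phenols.

**Compound list**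

1 | 3,5-bis(benzyloxy)phenol | Oc1cc(OCc2ccccc2)cc(OCc2ccccc2)c1 | starting material
2 | [3,5-bis(benzyloxy)phenoxy]tri(propan-2-yl)silane | CC(C)[Si](Oc1cc(OCc2ccccc2)cc(OCc2ccccc2)c1)(C(C)C)C(C)C | intermediate
3 | 2,2-dimethyloxetane | CC1(C)CCO1 | starting material
4 | [2,6-bis(benzyloxy)-4-{[tri(propan-2-yl)silyl]oxy}phenyl]lithium (formed in the flask, not isolated) | [Li]c1c(OCc2ccccc2)cc(O[Si](C(C)C)(C(C)C)C(C)C)cc1OCc1ccccc1 | intermediate
5 | 4-[2,6-bis(benzyloxy)-4-{[tri(propan-2-yl)silyl]oxy}phenyl]-2-methylbutan-2-ol | CC(C)(O)CCc1c(OCc2ccccc2)cc(O[Si](C(C)C)(C(C)C)C(C)C)cc1OCc1ccccc1 | intermediate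
6 | 3,5-bis(benzyloxy)-4-(3-hydroxy-3-methylbutyl)phenol | CC(C)(O)CCc1c(OCc2ccccc2)cc(O)cc1OCc1ccccc1 | intermediate
7 | 2,4-bis(benzyloxy)-6-hydroxy-3-(3-hydroxy-3-methylbutyl)benzaldehyde | CC(C)(O)CCc1c(OCc2ccccc2)cc(O)c(C=O)c1OCc1ccccc1 | intermediate
8 | methyl 2-[4-(benzyloxy)phenyl]acetate | COC(=O)Cc1ccc(OCc2ccccc2)cc1 | starting material
9 | lithium 2-[4-(benzyloxy)phenyl]-1-methoxyethen-1-olate (lithium enolate of 8, formed in the flask, not isolated) | [Li]OC(OC)=Cc1ccc(OCc2ccccc2)cc1 | intermediate
10 | methyl 2-[4-(benzyloxy)phenyl]-2-bromoacetate (racemic) | COC(=O)C(Br)c1ccc(OCc2ccccc2)cc1 | intermediate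
11 | methyl 2-[3,5-bis(benzyloxy)-2-formyl-4-(3-hydroxy-3-methylbutyl)phenoxy]-2-[4-(benzyloxy)phenyl]acetate (racemic) | COC(=O)C(Oc1cc(OCc2ccccc2)c(CCC(C)(C)O)c(OCc2ccccc2)c1C=O)c1ccc(OCc2ccccc2)cc1 | intermediate
12 | 2-[3,5-bis(benzyloxy)-2-(hydroxymethyl)-4-(3-hydroxy-3-methylbutyl)phenoxy]-2-[4-(benzyloxy)phenyl]ethan-1-ol (racemic) | OCC(Oc1cc(OCc2ccccc2)c(CCC(C)(C)O)c(OCc2ccccc2)c1CO)c1ccc(OCc2ccccc2)cc1 | intermediate
13 | 2,4-bis(benzyloxy)-6-{1-[4-(benzyloxy)phenyl]-2-oxoethoxy}-3-(3-hydroxy-3-methylbutyl)benzaldehyde (racemic; key-step precursor) | CC(C)(O)CCc1c(OCc2ccccc2)cc(OC(C=O)c2ccc(OCc3ccccc3)cc2)c(C=O)c1OCc1ccccc1 | intermediate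
14 | 5,7-bis(benzyloxy)-2-[4-(benzyloxy)phenyl]-3-hydroxy-6-(3-hydroxy-3-methylbutyl)-2,3-dihydro-4H-chromen-4-one (racemic, mixture of diastereomers; key-step product) | CC(C)(O)CCc1c(OCc2ccccc2)cc2OC(c3ccc(OCc4ccccc4)cc3)C(O)C(=O)c2c1OCc1ccccc1 | intermediate
15 | 5,7-bis(benzyloxy)-2-[4-(benzyloxy)phenyl]-6-(3-hydroxy-3-methylbutyl)chromane-3,4-dione (racemic, formed in the flask, not isolated) | CC(C)(O)CCc1c(OCc2ccccc2)cc2OC(c3ccc(OCc4ccccc4)cc3)C(=O)C(=O)c2c1OCc1ccccc1 | intermediate
16 | 5,7-bis(benzyloxy)-2-[4-(benzyloxy)phenyl]-3-hydroxy-6-(3-hydroxy-3-methylbutyl)-4H-chromen-4-one | CC(C)(O)CCc1c(OCc2ccccc2)cc2oc(-c3ccc(OCc4ccccc4)cc3)c(O)c(=O)c2c1OCc1ccccc1 | intermediate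
17 | 3,5,7-trihydroxy-6-(3-hydroxy-3-methylbutyl)-2-(4-hydroxyphenyl)-4H-chromen-4-one | CC(C)(O)CCc1c(O)cc2oc(-c3ccc(O)cc3)c(O)c(=O)c2c1O | target

**Step count**

Total: 11 steps. Longest linear sequence: 10 steps (1 to 17 through steps 1–4 and 6–11); step 5 is the one-step side branch.

**Steps most likely to fail**

1. Step 9 (proposed new method). The carbene may engage the aliphatic formyl group first, and its Breslow intermediate may then expel the ring A aryloxide (internal redox of an α-aryloxy aldehyde) to give an aryl arylacetate. Free base may instead enolise the aliphatic aldehyde, leading to a 5-exo aldol closure onto the aromatic formyl group. The 2,6-dioxygenated formyl group may also be too hindered to form its Breslow intermediate, so that nothing turns over. The fallback sets out from 13 and uses a reductive rather than a catalytic polarity reversal: SmI2 in THF with t-BuOH at −78 °C should form the ketyl of the aromatic aldehyde, which adds to the aliphatic formyl group in the same 6-exo sense (intramolecular pinacol coupling) to give 5,7-bis(benzyloxy)-2-[4-(benzyloxy)phenyl]-6-(3-hydroxy-3-methylbutyl)chromane-3,4-diol F1 as a diastereomer mixture. Oxidation of both carbinols with IBX in DMSO at rt, which does not cleave 1,2-diols, should give dione 15, which tautomerises to flavonol 16, where the route is rejoined.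

2. Step 2. The hindered 2,6-dialkoxyaryllithium may attack the BF3-bound oxetane too slowly, so that Lewis-acid ionisation at the tertiary C–O bond (elimination to a homoallylic alcohol) and simple protonation of the aryllithium take over. The fallback sets out from 2: aryllithium 4 is formed as before, treated with CuI and then 1-bromo-3-methylbut-2-ene at −78 to 0 °C to give {3,5-bis(benzyloxy)-4-(3-methylbut-2-en-1-yl)phenoxy}tri(propan-2-yl)silane F2. Mukaiyama hydration of the trisubstituted alkene (Co(acac)2, PhSiH3, O2, THF, rt) should then give the Markovnikov tertiary alcohol 5, where the route is rejoined.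

3. Step 8. The α-aryl-α-aryloxy aldehyde may enolise during the oxidation or on isolation, followed by aldol closure onto the aromatic formyl group or decomposition on silica. The fallback sets out from 11 and keeps the aromatic formyl group intact throughout, so that no oxidation is needed. Saponification (LiOH, THF–H2O, 0 °C) should give 2-[3,5-bis(benzyloxy)-2-formyl-4-(3-hydroxy-3-methylbutyl)phenoxy]-2-[4-(benzyloxy)phenyl]acetic acid F3. Coupling with ethanethiol (EDC·HCl, DMAP, CH2Cl2) should give S-ethyl 2-[3,5-bis(benzyloxy)-2-formyl-4-(3-hydroxy-3-methylbutyl)phenoxy]-2-[4-(benzyloxy)phenyl]ethanethioate F4. Fukuyama reduction (Et3SiH, 10% Pd/C, acetone, rt) should then deliver dialdehyde 13 under neutral conditions, where the route is rejoined.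

**Further compounds**

F1 | step 9 | 5,7-bis(benzyloxy)-2-[4-(benzyloxy)phenyl]-6-(3-hydroxy-3-methylbutyl)chromane-3,4-diol (racemic, mixture of diastereomers) | CC(C)(O)CCc1c(OCc2ccccc2)cc2OC(c3ccc(OCc4ccccc4)cc3)C(O)C(O)c2c1OCc1ccccc1
F2 | step 2 | {3,5-bis(benzyloxy)-4-(3-methylbut-2-en-1-yl)phenoxy}tri(propan-2-yl)silane | CC(C)=CCc1c(OCc2ccccc2)cc(O[Si](C(C)C)(C(C)C)C(C)C)cc1OCc1ccccc1
F3 | step 8 | 2-[3,5-bis(benzyloxy)-2-formyl-4-(3-hydroxy-3-methylbutyl)phenoxy]-2-[4-(benzyloxy)phenyl]acetic acid (racemic) | OC(=O)C(Oc1cc(OCc2ccccc2)c(CCC(C)(C)O)c(OCc2ccccc2)c1C=O)c1ccc(OCc2ccccc2)cc1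
F4 | step 8 | S-ethyl 2-[3,5-bis(benzyloxy)-2-formyl-4-(3-hydroxy-3-methylbutyl)phenoxy]-2-[4-(benzyloxy)phenyl]ethanethioate (racemic) | CCSC(=O)C(Oc1cc(OCc2ccccc2)c(CCC(C)(C)O)c(OCc2ccccc2)c1C=O)c1ccc(OCc2ccccc2)cc1
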